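Take the three earlier runs and question them before touching the new flasks.

in all of them: electrophile 0.20 M
- grey: nucleophile 0.30 M; free base 0.056 M; run made earlier
- ochre: nucleophile 0.30 M; free base 0.13 M; run made earlier
- amber: nucleophile 0.30 M; free base 0.20 M; run made earlier
- south-west: nucleophile 0.300 M; free base 0.120 M; time 10 min
- north-east: nucleophile 0.300 M; free base 0.0600 M; time 10 min
- east: nucleophile 0.300 M; free base 0.240 M; time 10 min

- grey (time / min: electrophile / %, target / %): 0.500: 85, 10; 1.00: 82, 18; 2.00: 71, 33; 4.00: 61, 42; 8.00: 53, 45
- ochre (time / min: electrophile / %, target / %): 0.500: 84, 13; 1.00: 78, 23; 2.00: 72, 29; 4.00: 57, 42; 8.00: 47, 46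
- amber (time / min: electrophile / %, target / %): 0.500: 86, 13; 1.00: 83, 21; 2.00: 69, 36; 4.00: 60, 41; 8.00: 48, 51

(readings scatter by 2 percentage points)

- steps under discussion: 2 nucleophile -> self-condensation product; nucleophile + acid set free <-> protonated nucleophile; electrophile + nucleophile -> acid set free + target; acid set free + target -> side product; acid set free + free base <-> salt of the base

- part of the electrophile that has reacted at the end, south-west
- part of the electrophile that has reacted at the end, north-east
- part of the electrophile that has reacted at the end, east
- what raising the concentration of free base from its lowest to its highest value here does to the part of the electrophile that has reacted (changes below 5 percentage points count as none) (it rises / it falls / no change)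

Does the free base change the outcome? Not that I can read. Electrophile left at 8.00 min is 53% in grey, 47% in ochre and 48% in amber.

But that spread, 6 percentage points, is wider than the margin of 5 points. True, but a difference of two readings carries a scatter of 2.8 points. At 2.00 min the order also changes: amber 69%, grey 71%, ochre 72%. So I pool the runs.

Why does the electrophile slow down? Pooled, it falls from 59.3% at 4.00 min to 49.3% at 8.00 min, a loss of 0.0461 min⁻¹. Yet it has used 0.101 M, less than the 0.30 M of nucleophile charged. I suspect the nucleophile is going elsewhere too. That is a suspicion, not a reading.

What do you freeze? Carrying the late loss on to 10 min gives 2.66 L mol⁻¹ for what I call the nucleophile dose: the natural logarithm of electrophile charged over electrophile left at the asked time, divided by the nucleophile charged. I assume it stays the same when the nucleophile charge changes.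

Isn't the late loss still slowing? Yes, the earlier loss was faster, so my figure may err slightly high.

My reckoning gives 55.0% reacted in each of the three flasks, with no change from the free base.

The forecast gives 54% for south-west, 51% for north-east and 55% for east, with the trend no change. Its ground is: “The nucleophile must therefore be disappearing, most likely by self-condensation, which is independent of base.” It puts north-east lower than I do.

The flasks give 54.3% for south-west, 53.4% for north-east and 55.6% for east, so the trend is no change, with a change of 2.1 points.

    2 nucleophile → self-condensation product (k = 0.0100 L mol⁻¹ s⁻¹)
    nucleophile + acid set free ⇌ protonated nucleophile, settled at all times (K = 150 L mol⁻¹)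
    electrophile + nucleophile → acid set free + target (k = 0.0180 L mol⁻¹ s⁻¹)
    acid set free + target → side product (k = 0.0160 L mol⁻¹ s⁻¹)
    acid set free + free base ⇌ salt of the base (K = 19.0 L mol⁻¹, k = 0.160 L mol⁻¹ s⁻¹)

At 10.0 min, south-west has 8.8% of its nucleophile still free, less than the 46% of its electrophile left. That electrophile left returns a dose of 2.61 L mol⁻¹. Now put the carried 2.66 L mol⁻¹ on a neighbour flask, like south-west but with 0.18 M of nucleophile: the dose gives 38.0% reacted. That neighbour flask itself gives 40.4%.

The data were generated by integration on assumed constants.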